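## The problem

1. The target is a linear phlorotannin-type octamer: eight benzene rings, lettered A to H, are joined only through seven diaryl ether oxygens, so seven Ar–O–Ar bonds must be placed among 28 oxygens while the other 21 stay free hydroxyls.
2. In each ring, position 1 is taken here as the carbon bearing the ether oxygen toward the preceding ring (in ring A, toward ring B). Ring A then has hydroxyls at 2, 4 and 6; ring B hydroxyls at 3 and 4 and the ether to ring C at 5; rings C, E and G hydroxyls at 3, 4 and 5 and the next ether at 6; rings D and F hydroxyls at 3 and 5 and the next ether at 4; ring H hydroxyls at 3, 4 and 5.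
3. There is no stereocentre and the aryl–oxygen bonds rotate freely, so nothing has to be controlled stereochemically; the difficulty is purely regiochemical.
4. Six of the seven ether oxygens stand on a carbon flanked by two oxygen-bearing carbons (position 1 of ring A, position 6 of rings C, E and G, position 4 of rings D and F), and every ring is strongly electron-rich, which works against both nucleophilic aromatic substitution and copper-mediated coupling.
5. The free polyphenol, with catechol- and pyrogallol-type arrays in rings B, C, E, G and H, is sensitive to air and base, so the hydroxyls must travel masked (here as methyl ethers) and be released together at the end under acidic, non-oxidising conditions.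
6. The rings D–E pair recurs as rings F–G, which invites one reusable two-ring building block.
7. The key step rests on the oxygen pattern of ring A: hydroxyls on alternate carbons 2, 4 and 6 with the ether oxygen on carbon 1 between two of them is the pattern of a triketide with an aryloxyacetyl starter. Ring A can therefore be folded from an open-chain methyl 6-aryloxy-3,5-dioxohexanoate by one C–C bond between chain carbons 6 and 1, with its crowded ether already present as an ordinary alkyl aryl ether.

## Retrosynthesis

**Release of the hydroxyls (30 from 29).** The 21 O–CH3 bonds of the permethyl ether 29 are cut last. Methyl is preferred to benzyl because 21 benzyl groups would crowd every coupling and because the cheapest building blocks already carry methyl ethers. 29 is stable to air, base and chromatography, which 30 is not. The forward step asks one reagent to cleave every methyl ether and no diaryl ether.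

**Ring H (29 from 27 and 28).** The ether between position 6 of ring G and position 1 of ring H is cut to the heptameric phenol 27 and the purchasable iodide 28. The polarity is chosen so that the halide sits on a carbon with two ortho hydrogens; the reverse polarity would demand displacement at a carbon flanked by methoxy and aryloxy groups. The forward reaction must arylate a phenoxide that is shielded on both sides.

**The repeat unit (27 from 24, and 24 from 19, each with 21).** Phenol 27 is traced through formate 26 to aldehyde 25, and 25 is cut at the ether between position 6 of ring E and position 1 of ring F into phenol 24 and the two-ring bromide 21. The same two moves take 24 through 23 and 22 back to the three-ring phenol 19 and a second molecule of 21. Cutting between the pairs rather than ring by ring saves four steps and again puts the halide on the only unhindered carbon of the pair. The formyl group of 21 must survive the copper step and then be exchanged for hydroxyl.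

**The block (21 from 20 and 16; 16 from 14).** The ether between position 4 of ring D and position 1 of ring E is cut to the bromophenol 20 and the fluoroaldehyde 16. Here substitution needs no metal, because the formyl group of 16 activates the ortho fluoride, so the bromide of 20 is untouched. The formyl group also sits exactly on the carbon that must later bear oxygen. 16 comes from 14 by formylation through 15, the two open positions of 14 being equivalent.

**Ring C (19 from 13 and 16).** Phenol 19 is traced through formate 18 to aldehyde 17, which is cut at the ether between position 5 of ring B and position 1 of ring C into the two-ring phenol 13 and 16. This is the one ether not flanked on both sides, and the same substitution/oxidation pair as in the block serves it.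

**Unmasking ring B (13 from 12 from 11).** The phenol of 13 is traced to the benzyl ether 12, and the three methyl ethers of ring A in 12 to the triol 11. Benzyl is the one group that distinguishes the ring B oxygen destined for ring C from all methylated oxygens.

**Ring A (11 from 9, the key cut).** One C–C bond of ring A, between the ether-bearing carbon and its hydroxyl-bearing neighbour, is cut, passing through the trione tautomer 10 to the open-chain diketo ester 9. The alternative, cutting the A–B ether, would require coupling at the most hindered and most electron-rich carbon of that end. The chosen cut replaces it by an alkyl aryl ether that any phenol forms with a bromoacetate. The forward reaction must make chain carbon 6 attack the ester in preference to the enol oxygen.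

**The chain (9 from 6 and 7; 6 from 4 and 5; 4 from 1).** The C4–C5 bond of 9 is cut to the aryloxyacetate 6 and the dianion 8 of methyl acetoacetate 7. 6 is cut at its alkyl–oxygen bond to phenol 4 and methyl bromoacetate 5. 4 is traced through formate 3 and the benzyl ether 2 to the commercial aldehyde 1, whose substitution pattern is already that of ring B.

## Roads not taken

**Alternative 1:** Both ether bonds of ring C are cut at once, with ring C as a doubly electrophilic linchpin: the cationic cyclopentadienylruthenium complex A1 of 1,2-dichloro-3,4,5-trimethoxybenzene (divalent ruthenium).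
- Forward step: the phenoxide of 13 would displace the chloride at position 1, the phenoxide of 4-(benzyloxy)-3,5-dimethoxyphenol A2 the chloride at position 6, and photolysis in acetonitrile would release the four-ring benzyl ether A3.
- Merits: metal activation makes substitution possible near room temperature even with crowded phenoxides, and two hindered ethers form in one flask with no formyl-to-hydroxyl exchange. In bond economy at ring C this is better than the chosen route, which needs steps 9, 10 and 12 for the same two ethers.
- Weak points: the two chlorides are adjacent and both activated, so the order of attack rests only on a steric bias (hydrogen versus methoxy neighbour), and misordered or doubly substituted isomers would be hard to separate. Three methoxy donors and the first aryloxy group lower the electrophilicity of the complex. One equivalent of ruthenium is consumed per pentaoxygenated ring, three times over the octamer. The road also leaves open where 13 comes from.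
- Comparison: the chosen plan sets against it regiochemistry fixed by the position of the formyl group in 16, a block 21 used twice, cheap reagents, and a ring A whose ether is built, not coupled.

**Alternative 2:** The C1–C6 bond inside ring C is cut, and the ring is grown from a squaric ester.
- Forward step: thermolysis of cyclobutenone A4 would open it to a dienylketene whose 6-electron closure and tautomerisation give the three-ring phenol A5, which is identical with 19.
- Merits: no substitution is needed on the crowded ring, the conditions are neutral, and the only free hydroxyl is the one needed next.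
- Weak points: A4 would have to be assembled from a squaric ester and a β-metallated aryl vinyl ether, a species prone to expel aryloxide, followed by O-methylation of a tertiary alkoxide. The whole sequence would have to be repeated for rings E and G on ever larger partners.
- Comparison: the chosen route reaches the same compound from 13 in two ordinary steps (9 and 10), so nothing is gained in step count. Alternative 2 is better in one respect: it avoids substitution on the donor-rich fluoroarene 16. Against that the chosen plan sets a one-step building block and reactions of a very common type.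

**Alternative 3:** Two C–C bonds of ring D (2–3 and 1–6) are cut, so that ring D is created while two halves are joined.
- Forward step: heating the cyclobutenone A6, which carries rings E to H, with the ethynyl ether A7 of rings A to C would give, by ketene cycloaddition, ring opening and 6-electron closure, the octamer A8 with a free hydroxyl at position 3 and an ethyl ether at position 5 of ring D.
- Merits: this is the most convergent road, with a shorter longest linear sequence than the 15 steps of the chosen plan, and the regiochemistry of this benzannulation is dependable.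
- Weak points: aryl ethynyl ethers of hindered, electron-rich phenols are thermally fragile and need several steps from 19. 4-Aryloxycyclobutenones of this size are not an established substrate class. Both halves still require the same ether-forming chemistry as the chosen route. The untested union would be staked on two advanced fragments at the very end.
- Comparison: the chosen plan concedes the convergence. It sets against it that its single unprecedented step comes at step 5 on cheap material, with a one-step bypass, and that everything after it is standard.

Key step: step 5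

## Route

Remarks on the chemistry: compounds 1, 5, 7, 14, 20 and 28 are taken as catalogue compounds. The target has no stereogenic element, so no step has a stereochemical task. "Permethylated" means that every oxygen not otherwise named is a methyl ether; ring positions follow the convention set out under "The problem".

Step 1
Reactants: 1 5-hydroxy-3,4-dimethoxybenzaldehyde
Product: 2 3-(benzyloxy)-4,5-dimethoxybenzaldehyde
Conditions: BnBr, K2CO3, DMF, rt
Reagents that add atoms: benzyl bromide, BrCc1ccccc1
Why: Williamson O-benzylation of the only free phenol; the benzyl ether marks the ring B oxygen that will later carry ring C and can be removed by hydrogenolysis without touching methyl or aryl ethers.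

Step 2
Reactants: 2 3-(benzyloxy)-4,5-dimethoxybenzaldehyde
Product: 4 3-(benzyloxy)-4,5-dimethoxyphenol, via aryl formate 3 (not isolated)
Conditions: mCPBA, CH2Cl2, 0 °C to rt; then K2CO3 (cat.), MeOH, rt
Reagents that add atoms: mCPBA (3-chloroperoxybenzoic acid), OOC(=O)c1cccc(Cl)c1
Why: Baeyer–Villiger oxidation in which the electron-rich trialkoxyphenyl group migrates in preference to hydride, followed by mild methanolysis of the formate; the benzyl ether is inert to both.

Step 3
Reactants: 4 3-(benzyloxy)-4,5-dimethoxyphenol; 5 methyl bromoacetate
Product: 6 methyl 2-[3-(benzyloxy)-4,5-dimethoxyphenoxy]acetate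
Conditions: K2CO3, acetone, reflux
Reagents that add atoms: none
Why: Williamson ether synthesis (SN2) of an unhindered phenoxide with an activated primary bromide; this easy O-alkylation creates what will become the crowded A–B ether.

Step 4
Reactants: 6 methyl 2-[3-(benzyloxy)-4,5-dimethoxyphenoxy]acetate; 7 methyl acetoacetate
Product: 9 methyl 6-[3-(benzyloxy)-4,5-dimethoxyphenoxy]-3,5-dioxohexanoate, via methyl acetoacetate dianion 8 (not isolated)
Conditions: 7 (2.2 equiv), NaH, THF, 0 °C; n-BuLi, 0 °C; then 6, 0 °C to rt; aq. HCl
Reagents that add atoms: none
Why: Claisen-type acylation of the acetoacetate dianion at its terminal carbon by ester 6; the dianion is used in excess because the diketo ester formed consumes base, and alkoxy- and aryloxyacetates are established acyl donors in this reaction.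

Step 5
Reactants: 9 methyl 6-[3-(benzyloxy)-4,5-dimethoxyphenoxy]-3,5-dioxohexanoate
Product: 11 2-[3-(benzyloxy)-4,5-dimethoxyphenoxy]benzene-1,3,5-triol, via cyclohexanetrione tautomer 10 (not isolated)
Conditions: Mg(OMe)2 (4 equiv), MeOH, reflux, Ar; then aq. HCl, 0 °C
Reagents that add atoms: none
Why: Proposed new method: Mg(OMe)2 converts 9 into its magnesium enolates; the minor enolate at carbon 6, whose formation is helped by the acidifying aryloxy group, adds to the ester carbonyl at carbon 1, methoxide leaves, and trione 10 tautomerises at once to the aromatic triol 11, whose phenoxide is the thermodynamic sink. The closest known reaction types are the Mg(OMe)2-mediated Claisen cyclisation of 3,5,7-triketo esters to acylphloroglucinols, the alkoxide-mediated closure of 5-oxo esters to cyclohexane-1,3-diones and the enzymatic fold of a triketide to phloroglucinol; what is new is that the nucleophilic carbon is activated by one carbonyl and an aryloxy group instead of two carbonyls. Ring A closes in a 6-(enolendo)-exo-trig Claisen mode, and the one new C–C bond joins the ether-bearing carbon to its hydroxyl-bearing neighbour. No stereocentre is created. The step needs C-acylation at carbon 6 to prevail over O-acylation by the carbon 5 enol oxygen (which would give a 4-hydroxy-2-pyrone) and over retro-Claisen cleavage of the 1,3-diketone by methoxide. Divalent magnesium holds the dicarbonyl oxygens as a chelate, which blunts the enol oxygen as a nucleophile and shields the ketones from methoxide; a pyrone, if formed, should be reopened by methoxide under these conditions, whereas aromatisation is a one-way exit. The aryl ether is not at risk because the aryloxy group is alpha, not beta, to the ketone and cannot be expelled by elimination.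

Step 6
Reactants: 11 2-[3-(benzyloxy)-4,5-dimethoxyphenoxy]benzene-1,3,5-triol
Product: 12 1-(benzyloxy)-2,3-dimethoxy-5-(2,4,6-trimethoxyphenoxy)benzene
Conditions: Me2SO4, K2CO3, acetone, reflux
Reagents that add atoms: dimethyl sulfate, COS(=O)(=O)OC
Why: Exhaustive Williamson O-methylation under the conditions that turn phloroglucinol into 1,3,5-trimethoxybenzene; the weak base and hard electrophile keep C-methylation of the phloroglucinol ring low.

Step 7
Reactants: 12 1-(benzyloxy)-2,3-dimethoxy-5-(2,4,6-trimethoxyphenoxy)benzene
Product: 13 2,3-dimethoxy-5-(2,4,6-trimethoxyphenoxy)phenol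
Conditions: H2 (1 atm), 10% Pd/C, EtOAc/MeOH, rt
Reagents that add atoms: none
Why: Catalytic hydrogenolysis cleaves only the benzyl ether; methyl ethers and the diaryl ether are inert, so the single phenol appears at position 5 of ring B.

Step 8
Reactants: 14 5-fluoro-1,2,3-trimethoxybenzene
Product: 16 6-fluoro-2,3,4-trimethoxybenzaldehyde, via chloro(methoxy)methyl arene 15 (not isolated)
Conditions: Cl2CHOMe, TiCl4, CH2Cl2, 0 °C; then H2O
Reagents that add atoms: dichloromethyl methyl ether, COC(Cl)Cl; water, O
Why: Rieche formylation (electrophilic aromatic substitution); the two open positions of 14 are equivalent, each ortho to fluorine and methoxy and para to a methoxy group, so one aldehyde results after hydrolysis of 15.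

Step 9
Reactants: 13 2,3-dimethoxy-5-(2,4,6-trimethoxyphenoxy)phenol; 16 6-fluoro-2,3,4-trimethoxybenzaldehyde
Product: 17 6-[2,3-dimethoxy-5-(2,4,6-trimethoxyphenoxy)phenoxy]-2,3,4-trimethoxybenzaldehyde
Conditions: K2CO3, DMF, 100 °C
Reagents that add atoms: none
Why: Nucleophilic aromatic substitution (addition–elimination) of the fluoride ortho to the formyl group by the phenoxide of 13; the formyl group activates the ring and marks the carbon that will carry the next oxygen.

Step 10
Reactants: 17 6-[2,3-dimethoxy-5-(2,4,6-trimethoxyphenoxy)phenoxy]-2,3,4-trimethoxybenzaldehyde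
Product: 19 6-[2,3-dimethoxy-5-(2,4,6-trimethoxyphenoxy)phenoxy]-2,3,4-trimethoxyphenol, via rings A to C aryl formate 18 (not isolated)
Conditions: mCPBA, CH2Cl2, 0 °C; then K2CO3 (cat.), MeOH, rt, Ar
Reagents that add atoms: mCPBA (3-chloroperoxybenzoic acid), OOC(=O)c1cccc(Cl)c1
Why: Baeyer–Villiger oxidation with migration of the 2,6-dioxygenated aryl group, then methanolysis of formate 18; the new phenol at position 6 of ring C is the only free hydroxyl in the molecule.

Step 11
Reactants: 20 4-bromo-2,6-dimethoxyphenol; 16 6-fluoro-2,3,4-trimethoxybenzaldehyde
Product: 21 6-(4-bromo-2,6-dimethoxyphenoxy)-2,3,4-trimethoxybenzaldehyde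
Conditions: Cs2CO3, DMF, 110 °C, Ar
Reagents that add atoms: none
Why: Nucleophilic aromatic substitution as in step 9; without copper the aryl bromide of 20 is a spectator, so the product carries both the handle for the later coupling (bromide on ring D) and the masked phenol (formyl on ring E).

Step 12
Reactants: 19 6-[2,3-dimethoxy-5-(2,4,6-trimethoxyphenoxy)phenoxy]-2,3,4-trimethoxyphenol; 21 6-(4-bromo-2,6-dimethoxyphenoxy)-2,3,4-trimethoxybenzaldehyde
Product: 22 permethylated rings A to E aldehyde (formyl at position 6 of ring E)
Conditions: CuI (20 mol %), picolinic acid (40 mol %), K3PO4, DMSO, 100 °C, Ar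
Reagents that add atoms: none
Why: Ullmann-type diaryl ether synthesis catalysed by monovalent copper with picolinic acid, a ligand system suited to phenols substituted at both ortho positions; the bromide of 21 has two ortho hydrogens and the non-enolisable aldehyde is tolerated.

Step 13
Reactants: 22 permethylated rings A to E aldehyde
Product: 24 permethylated rings A to E phenol (hydroxyl at position 6 of ring E), via rings A to E aryl formate 23 (not isolated)
Conditions: mCPBA, CH2Cl2, 0 °C; then K2CO3 (cat.), MeOH, rt, Ar
Reagents that add atoms: mCPBA (3-chloroperoxybenzoic acid), OOC(=O)c1cccc(Cl)c1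
Why: Baeyer–Villiger oxidation and formate methanolysis as in step 10; the formyl carbon is attached to the same 2,6-dioxygenated ring type, so aryl migration should again be favoured.

Step 14
Reactants: 24 permethylated rings A to E phenol; 21 6-(4-bromo-2,6-dimethoxyphenoxy)-2,3,4-trimethoxybenzaldehyde
Product: 25 permethylated rings A to G aldehyde (formyl at position 6 of ring G)
Conditions: CuI (20 mol %), picolinic acid (40 mol %), K3PO4, DMSO, 100 °C, Ar
Reagents that add atoms: none
Why: Second use of block 21 in the Ullmann-type copper-catalysed O-arylation of step 12; the reacting phenoxide has the same local environment as that of 19.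

Step 15
Reactants: 25 permethylated rings A to G aldehyde
Product: 27 permethylated rings A to G phenol (hydroxyl at position 6 of ring G), via rings A to G aryl formate 26 (not isolated)
Conditions: mCPBA, CH2Cl2, 0 °C; then K2CO3 (cat.), MeOH, rt, Ar
Reagents that add atoms: mCPBA (3-chloroperoxybenzoic acid), OOC(=O)c1cccc(Cl)c1
Why: Baeyer–Villiger oxidation and formate methanolysis as in steps 10 and 13.

Step 16
Reactants: 27 permethylated rings A to G phenol; 28 5-iodo-1,2,3-trimethoxybenzene
Product: 29 henicosa-O-methyl ether of the target (all 21 hydroxyls as methyl ethers)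
Conditions: CuI (20 mol %), picolinic acid (40 mol %), K3PO4, DMSO, 90 °C, Ar
Reagents that add atoms: none
Why: Ullmann-type copper-catalysed O-arylation as in step 12; the aryl iodide is unhindered and more reactive than a bromide, so only the phenoxide is crowded.

Step 17
Reactants: 29 henicosa-O-methyl ether of the target
Product: 30 the target octamer CNP0175816.0
Conditions: BBr3 (excess), CH2Cl2, −78 °C to rt; then MeOH, H2O, Ar
Reagents that add atoms: none
Why: Lewis-acid cleavage of all aryl methyl ethers (bromide attacks the methyl group of the boron-complexed ether); diaryl ethers are not cleaved because neither of their carbons is open to SN2 attack, and the acidic, oxygen-free work-up protects the polyphenol.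

## Compound list

1 | 5-hydroxy-3,4-dimethoxybenzaldehyde | COc1cc(C=O)cc(O)c1OC | starting material
2 | 3-(benzyloxy)-4,5-dimethoxybenzaldehyde | COc1cc(C=O)cc(OCc2ccccc2)c1OC | intermediate
3 | 3-(benzyloxy)-4,5-dimethoxyphenyl formate | COc1cc(OC=O)cc(OCc2ccccc2)c1OC | intermediate (not isolated)
4 | 3-(benzyloxy)-4,5-dimethoxyphenol | COc1cc(O)cc(OCc2ccccc2)c1OC | intermediate
5 | methyl bromoacetate | COC(=O)CBr | starting material
6 | methyl 2-[3-(benzyloxy)-4,5-dimethoxyphenoxy]acetate | COC(=O)COc1cc(OC)c(OC)c(OCc2ccccc2)c1 | intermediate
7 | methyl acetoacetate | COC(=O)CC(C)=O | starting material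
8 | methyl acetoacetate dianion (sodium lithium salt) | [CH2-]C(=O)[CH-]C(=O)OC.[Na+].[Li+] | intermediate (not isolated)
9 | methyl 6-[3-(benzyloxy)-4,5-dimethoxyphenoxy]-3,5-dioxohexanoate | COC(=O)CC(=O)CC(=O)COc1cc(OC)c(OC)c(OCc2ccccc2)c1 | intermediate (key-step precursor)
10 | 2-[3-(benzyloxy)-4,5-dimethoxyphenoxy]cyclohexane-1,3,5-trione | O=C1CC(=O)C(Oc2cc(OC)c(OC)c(OCc3ccccc3)c2)C(=O)C1 | intermediate (not isolated)
11 | 2-[3-(benzyloxy)-4,5-dimethoxyphenoxy]benzene-1,3,5-triol | Oc1cc(O)c(Oc2cc(OC)c(OC)c(OCc3ccccc3)c2)c(O)c1 | intermediate (key-step product)
12 | 1-(benzyloxy)-2,3-dimethoxy-5-(2,4,6-trimethoxyphenoxy)benzene | COc1cc(OC)c(Oc2cc(OC)c(OC)c(OCc3ccccc3)c2)c(OC)c1 | intermediate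
13 | 2,3-dimethoxy-5-(2,4,6-trimethoxyphenoxy)phenol | COc1cc(OC)c(Oc2cc(O)c(OC)c(OC)c2)c(OC)c1 | intermediate
14 | 5-fluoro-1,2,3-trimethoxybenzene | COc1cc(F)cc(OC)c1OC | starting material
15 | 2-[chloro(methoxy)methyl]-1-fluoro-3,4,5-trimethoxybenzene (racemic) | COC(Cl)c1c(F)cc(OC)c(OC)c1OC | intermediate (not isolated)
16 | 6-fluoro-2,3,4-trimethoxybenzaldehyde | COc1cc(F)c(C=O)c(OC)c1OC | intermediate
17 | 6-[2,3-dimethoxy-5-(2,4,6-trimethoxyphenoxy)phenoxy]-2,3,4-trimethoxybenzaldehyde (permethylated rings A to C aldehyde) | COc1cc(OC)c(Oc2cc(OC)c(OC)c(Oc3cc(OC)c(OC)c(OC)c3C=O)c2)c(OC)c1 | intermediate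
18 | 6-[2,3-dimethoxy-5-(2,4,6-trimethoxyphenoxy)phenoxy]-2,3,4-trimethoxyphenyl formate | COc1cc(OC)c(Oc2cc(OC)c(OC)c(Oc3cc(OC)c(OC)c(OC)c3OC=O)c2)c(OC)c1 | intermediate (not isolated)
19 | 6-[2,3-dimethoxy-5-(2,4,6-trimethoxyphenoxy)phenoxy]-2,3,4-trimethoxyphenol (permethylated rings A to C phenol) | COc1cc(OC)c(Oc2cc(OC)c(OC)c(Oc3cc(OC)c(OC)c(OC)c3O)c2)c(OC)c1 | intermediate
20 | 4-bromo-2,6-dimethoxyphenol | COc1cc(Br)cc(OC)c1O | starting material
21 | 6-(4-bromo-2,6-dimethoxyphenoxy)-2,3,4-trimethoxybenzaldehyde | COc1cc(Br)cc(OC)c1Oc1cc(OC)c(OC)c(OC)c1C=O | intermediate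
22 | permethylated rings A to E aldehyde: 6-[4-({6-[2,3-dimethoxy-5-(2,4,6-trimethoxyphenoxy)phenoxy]-2,3,4-trimethoxyphenyl}oxy)-2,6-dimethoxyphenoxy]-2,3,4-trimethoxybenzaldehyde | COc1cc(OC)c(Oc2cc(OC)c(OC)c(Oc3cc(OC)c(OC)c(OC)c3Oc3cc(OC)c(Oc4cc(OC)c(OC)c(OC)c4C=O)c(OC)c3)c2)c(OC)c1 | intermediate
23 | permethylated rings A to E aryl formate (formate of 24) | COc1cc(OC)c(Oc2cc(OC)c(OC)c(Oc3cc(OC)c(OC)c(OC)c3Oc3cc(OC)c(Oc4cc(OC)c(OC)c(OC)c4OC=O)c(OC)c3)c2)c(OC)c1 | intermediate (not isolated)
24 | permethylated rings A to E phenol (22 with hydroxyl in place of formyl at position 6 of ring E) | COc1cc(OC)c(Oc2cc(OC)c(OC)c(Oc3cc(OC)c(OC)c(OC)c3Oc3cc(OC)c(Oc4cc(OC)c(OC)c(OC)c4O)c(OC)c3)c2)c(OC)c1 | intermediate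
25 | permethylated rings A to G aldehyde (24 arylated at its hydroxyl by the ring D carbon of 21; formyl at position 6 of ring G) | COc1cc(OC)c(Oc2cc(OC)c(OC)c(Oc3cc(OC)c(OC)c(OC)c3Oc3cc(OC)c(Oc4cc(OC)c(OC)c(OC)c4Oc4cc(OC)c(Oc5cc(OC)c(OC)c(OC)c5C=O)c(OC)c4)c(OC)c3)c2)c(OC)c1 | intermediate
26 | permethylated rings A to G aryl formate (formate of 27) | COc1cc(OC)c(Oc2cc(OC)c(OC)c(Oc3cc(OC)c(OC)c(OC)c3Oc3cc(OC)c(Oc4cc(OC)c(OC)c(OC)c4Oc4cc(OC)c(Oc5cc(OC)c(OC)c(OC)c5OC=O)c(OC)c4)c(OC)c3)c2)c(OC)c1 | intermediate (not isolated)
27 | permethylated rings A to G phenol (hydroxyl at position 6 of ring G) | COc1cc(OC)c(Oc2cc(OC)c(OC)c(Oc3cc(OC)c(OC)c(OC)c3Oc3cc(OC)c(Oc4cc(OC)c(OC)c(OC)c4Oc4cc(OC)c(Oc5cc(OC)c(OC)c(OC)c5O)c(OC)c4)c(OC)c3)c2)c(OC)c1 | intermediate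
28 | 5-iodo-1,2,3-trimethoxybenzene | COc1cc(I)cc(OC)c1OC | starting material
29 | henicosa-O-methyl ether of the target (rings A to H, 21 methyl ethers) | COc1cc(OC)c(Oc2cc(OC)c(OC)c(Oc3cc(OC)c(OC)c(OC)c3Oc3cc(OC)c(Oc4cc(OC)c(OC)c(OC)c4Oc4cc(OC)c(Oc5cc(OC)c(OC)c(OC)c5Oc5cc(OC)c(OC)c(OC)c5)c(OC)c4)c(OC)c3)c2)c(OC)c1 | intermediate
30 | CNP0175816.0, the octameric polyphenol with 21 free hydroxyls (no stereocentre) | Oc1cc(O)c(Oc2cc(O)c(O)c(Oc3cc(O)c(O)c(O)c3Oc3cc(O)c(Oc4cc(O)c(O)c(O)c4Oc4cc(O)c(Oc5cc(O)c(O)c(O)c5Oc5cc(O)c(O)c(O)c5)c(O)c4)c(O)c3)c2)c(O)c1 | target

## Step count and least certain steps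

Total step count: 17. Longest linear sequence: 15 steps (steps 1 to 7, 9, 10 and 12 to 17); steps 8 and 11 lie on the building-block branch.

**Step 5 (key step, the only step marked as a proposed new method).**
- Most likely failure: ring closure through oxygen instead of carbon (lactonisation of the carbon 5 enol onto the ester without reopening), or retro-Claisen fragmentation of the diketone by methoxide before the slow enolisation toward carbon 6 leads to C–C bond formation. Both follow from carbon 6 being the least acidic of the three methylene groups.
- Fallback with known chemistry: phenol 4 is coupled with purchased 2-iodo-1,3,5-trimethoxybenzene under the copper/picolinic acid Ullmann conditions of step 12, the classical way to 2-aryloxy-1,3,5-trimethoxybenzenes. This gives 12 directly. The detour sets out from 4 and comes back at 12, bypassing 6, 9 and 11; it makes no compound outside the route and gives up the construction of ring A.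

**Step 12.**
- Most likely failure: slow C–O bond formation between a phenoxide shielded by methoxy and aryloxy neighbours and an electron-rich aryl bromide, so that hydrodebromination of the block and oxidative degradation of the phenoxide take over.
- Fallback: metal-free, ring-by-ring growth. Phenol 19 is treated with purchased 4-fluoro-2,6-dimethoxybenzaldehyde (K2CO3, DMF; the fluoride is para to the formyl group and has two ortho hydrogens) to give the permethylated rings A to D aldehyde F1. Baeyer–Villiger oxidation gives the rings A to D aryl formate F2, and methanolysis gives the rings A to D phenol F3 with its hydroxyl at position 4 of ring D. Substitution of 16 by F3, as in step 11, then gives 22. The detour sets out from 19 and comes back at 22.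

**Step 14.**
- Most likely failure: the same coupling on a five-ring phenol, with lower solubility, slower reaction and binding of the copper by the many ether oxygens, leading to stalled conversion.
- Fallback: the same ring-by-ring growth one pair further on. Phenol 24 and 4-fluoro-2,6-dimethoxybenzaldehyde give the permethylated rings A to F aldehyde F4. Baeyer–Villiger oxidation gives the rings A to F aryl formate F5 and methanolysis the rings A to F phenol F6. Substitution of 16 by F6 gives 25. The detour sets out from 24 and comes back at 25.

**Step 17.**
- Most likely failure: incomplete cleavage of some of the 21 methyl ethers, and oxidative loss of the polyphenol during aqueous work-up and chromatography.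
- Fallback: isolation through a stable derivative. After treatment of 29 with BBr3 and a methanol quench, the crude product is peracetylated (Ac2O, pyridine) to the henicosaacetate of the target F7, which can be purified on silica and freed from partially methylated material. Acid-catalysed methanolysis (HCl in MeOH, Ar) then releases 30. The detour sets out from 29 and comes back at 30.

## Further compounds

F0 | step 5 | none | none
F1 | step 12 | permethylated rings A to D aldehyde (formyl at position 4 of ring D) | COc1cc(OC)c(Oc2cc(OC)c(OC)c(Oc3cc(OC)c(OC)c(OC)c3Oc3cc(OC)c(C=O)c(OC)c3)c2)c(OC)c1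
F2 | step 12 | permethylated rings A to D aryl formate (formate of F3) | COc1cc(OC)c(Oc2cc(OC)c(OC)c(Oc3cc(OC)c(OC)c(OC)c3Oc3cc(OC)c(OC=O)c(OC)c3)c2)c(OC)c1
F3 | step 12 | permethylated rings A to D phenol (hydroxyl at position 4 of ring D) | COc1cc(OC)c(Oc2cc(OC)c(OC)c(Oc3cc(OC)c(OC)c(OC)c3Oc3cc(OC)c(O)c(OC)c3)c2)c(OC)c1
F4 | step 14 | permethylated rings A to F aldehyde (formyl at position 4 of ring F) | COc1cc(OC)c(Oc2cc(OC)c(OC)c(Oc3cc(OC)c(OC)c(OC)c3Oc3cc(OC)c(Oc4cc(OC)c(OC)c(OC)c4Oc4cc(OC)c(C=O)c(OC)c4)c(OC)c3)c2)c(OC)c1
F5 | step 14 | permethylated rings A to F aryl formate (formate of F6) | COc1cc(OC)c(Oc2cc(OC)c(OC)c(Oc3cc(OC)c(OC)c(OC)c3Oc3cc(OC)c(Oc4cc(OC)c(OC)c(OC)c4Oc4cc(OC)c(OC=O)c(OC)c4)c(OC)c3)c2)c(OC)c1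
F6 | step 14 | permethylated rings A to F phenol (hydroxyl at position 4 of ring F) | COc1cc(OC)c(Oc2cc(OC)c(OC)c(Oc3cc(OC)c(OC)c(OC)c3Oc3cc(OC)c(Oc4cc(OC)c(OC)c(OC)c4Oc4cc(OC)c(O)c(OC)c4)c(OC)c3)c2)c(OC)c1
F7 | step 17 | henicosaacetate of the target (all 21 hydroxyls as acetates) | CC(=O)Oc1cc(OC(C)=O)c(Oc2cc(OC(C)=O)c(OC(C)=O)c(Oc3cc(OC(C)=O)c(OC(C)=O)c(OC(C)=O)c3Oc3cc(OC(C)=O)c(Oc4cc(OC(C)=O)c(OC(C)=O)c(OC(C)=O)c4Oc4cc(OC(C)=O)c(Oc5cc(OC(C)=O)c(OC(C)=O)c(OC(C)=O)c5Oc5cc(OC(C)=O)c(OC(C)=O)c(OC(C)=O)c5)c(OC(C)=O)c4)c(OC(C)=O)c3)c2)c(OC(C)=O)c1
A1 | alternative 1 | (cyclopentadienyl)(1,2-dichloro-3,4,5-trimethoxybenzene)ruthenium hexafluorophosphate, divalent ruthenium | COc1cc(Cl)c(Cl)c(OC)c1OC.[Ru+2].c1cc[cH-]c1.F[P-](F)(F)(F)(F)F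
A2 | alternative 1 | 4-(benzyloxy)-3,5-dimethoxyphenol | COc1cc(O)cc(OC)c1OCc1ccccc1
A3 | alternative 1 | permethylated rings A to D tetramer with a benzyl ether at position 4 of ring D | COc1cc(OC)c(Oc2cc(OC)c(OC)c(Oc3cc(OC)c(OC)c(OC)c3Oc3cc(OC)c(OCc4ccccc4)c(OC)c3)c2)c(OC)c1
A4 | alternative 2 | 4-[(E)-2-[2,3-dimethoxy-5-(2,4,6-trimethoxyphenoxy)phenoxy]ethenyl]-2,3,4-trimethoxycyclobut-2-en-1-one (racemic) | O=C1C(OC)=C(OC)C1(OC)/C=C/Oc1cc(Oc2c(OC)cc(OC)cc2OC)cc(OC)c1OC
A5 | alternative 2 | permethylated rings A to C phenol with free hydroxyl at position 6 of ring C (identical with 19) | COc1cc(OC)c(Oc2cc(OC)c(OC)c(Oc3cc(OC)c(OC)c(OC)c3O)c2)c(OC)c1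
A6 | alternative 3 | 3-ethoxy-4-(aryloxy)cyclobut-2-en-1-one whose aryl group is the permethylated rings E to H unit (racemic) | CCOC1=CC(=O)C1Oc1cc(OC)c(OC)c(OC)c1Oc1cc(OC)c(Oc2cc(OC)c(OC)c(OC)c2Oc2cc(OC)c(OC)c(OC)c2)c(OC)c1
A7 | alternative 3 | ethynyl ether of the permethylated rings A to C phenol 19 | COc1cc(OC)c(Oc2cc(OC)c(OC)c(Oc3cc(OC)c(OC)c(OC)c3OC#C)c2)c(OC)c1
A8 | alternative 3 | octamer with free hydroxyl at position 3 of ring D, ethyl ether at position 5 of ring D and nineteen methyl ethers | COc1cc(OC)c(Oc2cc(OC)c(OC)c(Oc3cc(OC)c(OC)c(OC)c3Oc3cc(O)c(Oc4cc(OC)c(OC)c(OC)c4Oc4cc(OC)c(Oc5cc(OC)c(OC)c(OC)c5Oc5cc(OC)c(OC)c(OC)c5)c(OC)c4)c(OCC)c3)c2)c(OC)c1
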